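**Retrosynthetic overview**
1. Last C–C bond, C9–C11: B-alkyl Suzuki–Miyaura union of the left-half dienyl triflate 19 with the 9-BBN adduct of right-half olefin 27; the C6=C7–C8=C9 diene is the dienol triflate of enone 18.
2. Key disconnection, C3–C4 and C5–C10 together: rings A and B of the decalin arise in one operation from the monocyclic cyclobutanone 13 by rhodium-catalysed insertion of the tethered C4=C5 olefin into the C3–C10 bond (two-carbon ring expansion, four- to six-membered ring).
3. Enabling feature: in ring A the oxygenated C3 and the quaternary C10 are joined through C2–C1 and both flank the C4(gem-dimethyl)–C5 pair, so C3/C2/C1/C10 can be stored as a 2,2-disubstituted cyclobutanone and C4/C5 as a prenyl-type olefin held on C10 by the ring B carbons C6–C9.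
4. The cyclobutanone and its C10 stereocentre come from a cyclopropylidene alcohol (asymmetric epoxidation–semipinacol expansion); the right half (oxepane and cyclohexane rings in one cascade) comes from farnesyl acetate diepoxide.
5. Ring order: cyclopropane → cyclobutanone (step 3) → rings A + B (step 9); independently oxepane + cyclohexane (step 15); union (step 20).

Key step: step 9

Remark (assumption): target locants are used throughout (decalin C1–C10 with C3 carbinol, C4 gem-dimethyl, C5/C10 ring fusion; linker C11–C12; right half C13–C22 with the C17–O–C22 oxepane and C21 carbonyl; β is the face of the C10 methyl), and the carbinol carbon C9 of 12–17 is carried as a mixture of epimers because it becomes the ketone carbon of 18.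

**Route**

Step 1
Reactants: 1 1-[(tert-butyldimethylsilyl)oxy]propan-2-one; 2 (3-bromopropyl)triphenylphosphonium bromide
Product: 3 tert-butyl(2-cyclopropylidenepropoxy)dimethylsilane
Conditions: KOtBu (2.1 equiv), THF, 65 °C; then 1, 65 °C
Reagents that add atoms: none
Why: Wittig olefination, in which the cyclopropylidene ylide formed in the flask from 2 (ring closure, second deprotonation) converts the ketone into the alkylidenecyclopropane; no stereocentre is formed.

Step 2
Reactants: 3 tert-butyl(2-cyclopropylidenepropoxy)dimethylsilane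
Product: 4 2-cyclopropylidenepropan-1-ol
Conditions: Bu4NF, THF, 0 °C to rt
Reagents that add atoms: none
Why: Fluoride desilylation of a primary silyl ether is routine and leaves the strained olefin untouched.

Step 3
Reactants: 4 2-cyclopropylidenepropan-1-ol
Product: 6 (2R)-2-(hydroxymethyl)-2-methylcyclobutan-1-one, via oxaspiropentane 5 (not isolated)
Conditions: Ti(OiPr)4 (10 mol %), L-(+)-diethyl tartrate (12 mol %), t-BuOOH, 4 Å molecular sieves, CH2Cl2, −30 °C
Reagents that add atoms: tert-butyl hydroperoxide, CC(C)(C)OO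
Why: Tandem Sharpless asymmetric epoxidation–semipinacol ring expansion, known for 2-substituted 2-cyclopropylideneethanols: the L-(+)-tartrate complex should deliver oxygen to the face that gives (S)-5, and a cyclopropane C–C bond then migrates to C10 anti to the breaking C–O bond, which sets the quaternary C10 as (R).

Step 4
Reactants: 6 (2R)-2-(hydroxymethyl)-2-methylcyclobutan-1-one
Product: 7 (1R)-1-methyl-2-oxocyclobutane-1-carbaldehyde
Conditions: Dess–Martin periodinane, pyridine, CH2Cl2, 0 °C; used at once
Reagents that add atoms: none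
Why: Dess–Martin oxidation of the neopentyl primary alcohol under non-nucleophilic conditions; C10 is quaternary and cannot epimerise.

Step 5
Reactants: 8 4-methylpent-3-en-1-ol
Product: 9 4-methylpent-3-enal
Conditions: Dess–Martin periodinane, pyridine, CH2Cl2, 0 °C; used cold and at once
Reagents that add atoms: none
Why: Dess–Martin oxidation under buffered conditions should give the β,γ-unsaturated aldehyde without migration of the double bond into conjugation.

Step 6
Reactants: 9 4-methylpent-3-enal; 10 ethyltriphenylphosphonium iodide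
Product: 11 (2Z)-2-iodo-6-methylhepta-2,5-diene
Conditions: 10, n-BuLi, THF, rt; I2, −78 °C; NaN(SiMe3)2, −20 °C; then 9, −78 °C
Reagents that add atoms: iodine, II
Why: Stork–Zhao-type Wittig olefination with the α-iodo ylide made in the flask from 10 should give the (Z)-2-iodoalkene (iodine cis to the chain) under kinetic control.

Step 7
Reactants: 7 (1R)-1-methyl-2-oxocyclobutane-1-carbaldehyde; 11 (2Z)-2-iodo-6-methylhepta-2,5-diene
Product: 12 (2R)-2-[(2Z)-1-hydroxy-2,6-dimethylhepta-2,5-dien-1-yl]-2-methylcyclobutan-1-one (C9 epimers)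
Conditions: CrCl2 (4 equiv), NiCl2 (1 mol %), DMSO, rt
Reagents that add atoms: none
Why: Nozaki–Hiyama–Kishi coupling, in which the alkenylchromium reagent formed from 11 with retention of olefin geometry adds to the aldehyde and not to the ketone; the new carbinol centre C9 forms as an epimer mixture, which is harmless because C9 is oxidised in step 12.

Step 8
Reactants: 12 (2R)-2-[(2Z)-1-hydroxy-2,6-dimethylhepta-2,5-dien-1-yl]-2-methylcyclobutan-1-one
Product: 13 (2R)-2-[(2Z)-2,6-dimethyl-1-(triethylsilyloxy)hepta-2,5-dien-1-yl]-2-methylcyclobutan-1-one (C9 epimers)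
Conditions: Et3SiOTf, 2,6-lutidine, CH2Cl2, −78 °C
Reagents that add atoms: triethylsilyl trifluoromethanesulfonate, CC[Si](CC)(CC)OS(=O)(=O)C(F)(F)F
Why: Silylation with a silyl triflate under non-basic conditions protects the aldol-type alcohol against retro-aldol cleavage and keeps C10 a non-enolisable, configurationally fixed centre for step 9.

Step 9
Reactants: 13 (2R)-2-[(2Z)-2,6-dimethyl-1-(triethylsilyloxy)hepta-2,5-dien-1-yl]-2-methylcyclobutan-1-one
Product: 14 trans-fused 4,4,8,10-tetramethyl-9-(triethylsilyloxy)-Δ7-octalin-3-one (5α-H, 10β-methyl; C9 epimers), systematic name 1,1,4a,6-tetramethyl-5-(triethylsilyloxy)-3,4,4a,5,8,8a-hexahydronaphthalen-2(1H)-one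
Conditions: [Rh(C2H4)2Cl]2 (5 mol %), PMe2Ph (20 mol %), 1,4-dioxane, 110 °C, sealed tube
Reagents that add atoms: none
Why: Proposed new method: a monovalent rhodium centre, held near the ring by the tethered olefin, should insert oxidatively into the strained acyl–quaternary-carbon bond C3–C10 of the cyclobutanone, the C4=C5 olefin then undergoes syn migratory insertion into the Rh–C10 bond (C5–C10 formed), and acyl–alkyl reductive elimination from the seven-membered rhodacycle forms C3–C4, so that the olefin is formally inserted into the C3–C10 bond. The closest known reactions are the rhodium-catalysed "cut-and-sew" carboacylations, which give fused rings from benzocyclobutenones with trisubstituted olefins (a quaternary carbon next to the ketone is formed) and from saturated cyclobutanones carrying an alkyne on the α-carbon; a saturated cyclobutanone with an α-quaternary centre and a trisubstituted olefin is the new combination. Ring B is closed by 6-exo-trig carbometalation onto C5, and ring A arises by two-carbon expansion of the four-membered ring (a formal [4+2] coupling). C10 is not created here: oxidative addition and insertion proceed with retention at carbon, so its configuration comes from 6; C5 is set in the syn insertion, where the (Z)-olefin of the tether should force a half-chair for the nascent ring B with the C10 methyl pseudo-axial and the C5–C4 bond pseudo-equatorial (C4 must stay on rhodium), which places H5 anti to the C10 methyl (trans ring fusion). The step needs site selectivity for the hindered C3–C10 bond over C2–C3, which should follow because C–C insertion is reversible and only the C3–C10 rhodacycle can reach the tethered olefin, and olefin selectivity for C4=C5 over C7=C8, which could only close a three- or four-membered ring. Reductive elimination must also outrun β-hydride elimination from the tertiary alkylrhodium, which the small electron-rich phosphine and the constraint of the metallacycle should favour.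

Step 10
Reactants: 14 trans-fused 4,4,8,10-tetramethyl-9-(triethylsilyloxy)-Δ7-octalin-3-one
Product: 15 4,4,8,10-tetramethyl-9-(triethylsilyloxy)-Δ7-octalin-3β-ol (5α-H, 10β-methyl; C9 epimers)
Conditions: NaBH4, MeOH, 0 °C
Reagents that add atoms: none
Why: Hydride reduction of the only ketone, in which hydride should enter from the α face, away from the axial 4β- and 10β-methyl groups, and give the equatorial 3β-alcohol.

Step 11
Reactants: 15 4,4,8,10-tetramethyl-9-(triethylsilyloxy)-Δ7-octalin-3β-ol
Product: 16 3β-[(tert-butyldimethylsilyl)oxy]-4,4,8,10-tetramethyl-9-(triethylsilyloxy)-Δ7-octalin (C9 epimers)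
Conditions: t-BuMe2SiOTf, 2,6-lutidine, CH2Cl2, −78 to 0 °C
Reagents that add atoms: tert-butyldimethylsilyl trifluoromethanesulfonate, CC(C)(C)[Si](C)(C)OS(=O)(=O)C(F)(F)F
Why: A silyl triflate with 2,6-lutidine silylates even this neopentyl secondary alcohol.

Step 12
Reactants: 16 3β-[(tert-butyldimethylsilyl)oxy]-4,4,8,10-tetramethyl-9-(triethylsilyloxy)-Δ7-octalin
Product: 18 3β-[(tert-butyldimethylsilyl)oxy]-4,4,8,10-tetramethyl-Δ7-octalin-9-one (5α-H, 10β-methyl), via allylic alcohol 17 (not isolated)
Conditions: IBX (3 equiv), DMSO, rt to 40 °C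
Reagents that add atoms: none
Why: IBX in DMSO is known to cleave triethylsilyl ethers in the presence of tert-butyldimethylsilyl ethers and should then oxidise the allylic alcohol 17 to the enone in the same flask, which removes the temporary C9 stereocentre.

Step 13
Reactants: 18 3β-[(tert-butyldimethylsilyl)oxy]-4,4,8,10-tetramethyl-Δ7-octalin-9-one
Product: 19 3β-[(tert-butyldimethylsilyl)oxy]-4,4,8,10-tetramethyl-octalin-6,8-dien-9-yl trifluoromethanesulfonate (5α-H, 10β-methyl)
Conditions: KN(SiMe3)2, THF, −78 °C; PhNTf2, −78 to 0 °C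
Reagents that add atoms: N-phenylbis(trifluoromethanesulfonimide), O=S(=O)(N(c1ccccc1)S(=O)(=O)C(F)(F)F)C(F)(F)F
Why: Enolate O-triflation, in which deprotonation can only take the γ-hydrogen at C6 (C10 is quaternary) and the extended dienolate is triflated on oxygen to give the 2-triflyloxy-1,3-diene, that is, the C6=C7–C8=C9 diene of the target.

Step 14
Reactants: 20 (2E,6E)-farnesyl acetate
Product: 21 (6S,7S,10S)-6,7:10,11-diepoxy-(2E)-farnesyl acetate (17S,18S,21S in target locants)
Conditions: ent-Shi ketone (from L-sorbose, 0.6 equiv), Oxone (2KHSO5·KHSO4·K2SO4), K2CO3, Bu4NHSO4, MeCN/dimethoxymethane/aqueous buffer pH 10.5, 0 °C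
Reagents that add atoms: potassium peroxymonosulfate (active part of Oxone), [K+].[O-]S(=O)(=O)OO
Why: Shi asymmetric epoxidation, in which the dioxirane of the L-configured ketone should epoxidise the two electron-rich trisubstituted olefins to the (S,S) and (S) epoxides while the 2,3-olefin, deactivated by the allylic acetate, is left.

Step 15
Reactants: 21 (6S,7S,10S)-6,7:10,11-diepoxy-(2E)-farnesyl acetate
Product: 22 [2,2,5a-trimethyl-7-methylidene-3-(trimethylsilyloxy)decahydro-1-benzoxepin-6-yl]methyl acetate (trans-fused; H17 anti to the C18 methyl; C13 side chain equatorial; 21S)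
Conditions: Me3SiOTf (1.1 equiv), 2,6-di-tert-butyl-4-methylpyridine, CH2Cl2, −78 °C
Reagents that add atoms: trimethylsilyl trifluoromethanesulfonate, C[Si](C)(C)OS(=O)(=O)C(F)(F)F
Why: Lewis-acid epoxide-opening oxa-/carbacyclisation cascade, known for farnesyl-derived diepoxides: the silylated terminal epoxide is opened at C22 by the 17,18-epoxide oxygen, the resulting epoxonium is opened at C18 with inversion by the C13=C14 olefin through a chair transition state (trans-fused oxepane, H13 anti to the C18 methyl), and loss of a methyl proton gives the exocyclic olefin.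

Step 16
Reactants: 22 [2,2,5a-trimethyl-7-methylidene-3-(trimethylsilyloxy)decahydro-1-benzoxepin-6-yl]methyl acetate
Product: 23 [2,2,5a,7-tetramethyl-3-(trimethylsilyloxy)decahydro-1-benzoxepin-6-yl]methyl acetate (C14 methyl cis to the C18 methyl)
Conditions: H2 (1 atm), PtO2, EtOAc, rt
Reagents that add atoms: none
Why: Heterogeneous hydrogenation, in which hydrogen should add to the exocyclic olefin from the face opposite the axial C18 methyl and so give the axial C14 methyl of the target.

Step 17
Reactants: 23 [2,2,5a,7-tetramethyl-3-(trimethylsilyloxy)decahydro-1-benzoxepin-6-yl]methyl acetate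
Product: 24 6-(hydroxymethyl)-2,2,5a,7-tetramethyldecahydro-1-benzoxepin-3-ol (configuration at C13, C14, C17, C18 as in the target; 21S)
Conditions: K2CO3 (0.2 equiv), MeOH, rt
Reagents that add atoms: none
Why: Methanolysis cleaves both the acetate and the labile trimethylsilyl ether.

Step 18
Reactants: 24 6-(hydroxymethyl)-2,2,5a,7-tetramethyldecahydro-1-benzoxepin-3-ol
Product: 25 3-hydroxy-2,2,5a,7-tetramethyldecahydro-1-benzoxepine-6-carbaldehyde
Conditions: TEMPO (10 mol %), PhI(OAc)2, CH2Cl2, rt
Reagents that add atoms: none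
Why: Oxoammonium (TEMPO) oxidation takes the primary alcohol selectively over the hindered secondary one, and the equatorial aldehyde is configurationally stable at C13.

Step 19
Reactants: 25 3-hydroxy-2,2,5a,7-tetramethyldecahydro-1-benzoxepine-6-carbaldehyde; 26 methyltriphenylphosphonium bromide
Product: 27 6-ethenyl-2,2,5a,7-tetramethyldecahydro-1-benzoxepin-3-ol
Conditions: 26 (2.5 equiv), KN(SiMe3)2 (2.4 equiv), THF, 0 °C; then 25, 0 °C to rt
Reagents that add atoms: none
Why: Wittig methylenation with excess ylide (one equivalent is taken up by the free hydroxyl) should convert the aldehyde into the vinyl group without epimerisation at C13.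

Step 20
Reactants: 27 6-ethenyl-2,2,5a,7-tetramethyldecahydro-1-benzoxepin-3-ol; 19 3β-[(tert-butyldimethylsilyl)oxy]-4,4,8,10-tetramethyl-octalin-6,8-dien-9-yl trifluoromethanesulfonate
Product: 29 3-O-(tert-butyldimethylsilyl)-21-hydroxy coupled product (target skeleton with the 3β-silyl ether and the 21S oxepanol), via alkylborane 28 (not isolated)
Conditions: 27, 9-BBN (2.5 equiv), THF, rt; then 19, Pd(dppf)Cl2 (10 mol %), AsPh3, Cs2CO3, DMF/H2O, 50 °C
Reagents that add atoms: none
Why: B-alkyl Suzuki–Miyaura coupling, in which anti-Markovnikov hydroboration of the vinyl group gives 28 and this couples with the dienyl triflate (couplings of 2,6,6-trisubstituted cyclohexenyl triflates with B-alkyl-9-BBN reagents are well known); no stereocentre is formed.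

Step 21
Reactants: 29 3-O-(tert-butyldimethylsilyl)-21-hydroxy coupled product
Product: 30 3-O-(tert-butyldimethylsilyl) ether of the target (21-ketone)
Conditions: Dess–Martin periodinane, pyridine, CH2Cl2, 0 °C to rt
Reagents that add atoms: none
Why: Dess–Martin oxidation of the only free hydroxyl should give the oxepanone while the diene and the silyl ether are inert.

Step 22
Reactants: 30 3-O-(tert-butyldimethylsilyl) ether of the target
Product: 31 CNP0106412.1
Conditions: Bu4NF, THF, 50 °C
Reagents that add atoms: none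
Why: Fluoride desilylation releases the 3β-alcohol without touching any stereocentre.

**Compound list**
1 | 1-[(tert-butyldimethylsilyl)oxy]propan-2-one | CC(=O)CO[Si](C)(C)C(C)(C)C | starting material
2 | (3-bromopropyl)triphenylphosphonium bromide | BrCCC[P+](c1ccccc1)(c1ccccc1)c1ccccc1.[Br-] | starting material
3 | tert-butyl(2-cyclopropylidenepropoxy)dimethylsilane | CC(CO[Si](C)(C)C(C)(C)C)=C1CC1 | intermediate
4 | 2-cyclopropylidenepropan-1-ol | CC(CO)=C1CC1 | intermediate
5 | [(2S)-2-methyl-1-oxaspiro[2.2]pentan-2-yl]methanol | OC[C@]1(C)OC12CC2 | intermediate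
6 | (2R)-2-(hydroxymethyl)-2-methylcyclobutan-1-one | OC[C@@]1(C)CCC1=O | intermediate
7 | (1R)-1-methyl-2-oxocyclobutane-1-carbaldehyde | O=C[C@@]1(C)CCC1=O | intermediate
8 | 4-methylpent-3-en-1-ol | CC(C)=CCCO | starting material
9 | 4-methylpent-3-enal | CC(C)=CCC=O | intermediate
10 | ethyltriphenylphosphonium iodide | CC[P+](c1ccccc1)(c1ccccc1)c1ccccc1.[I-] | starting material
11 | (2Z)-2-iodo-6-methylhepta-2,5-diene | C/C(I)=C/CC=C(C)C | intermediate
12 | (2R)-2-[(2Z)-1-hydroxy-2,6-dimethylhepta-2,5-dien-1-yl]-2-methylcyclobutan-1-one (C9 epimers) | CC(C)=CC/C=C(/C)C(O)[C@@]1(C)CCC1=O | intermediate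
13 | (2R)-2-[(2Z)-2,6-dimethyl-1-(triethylsilyloxy)hepta-2,5-dien-1-yl]-2-methylcyclobutan-1-one (C9 epimers) | CC(C)=CC/C=C(/C)C(O[Si](CC)(CC)CC)[C@@]1(C)CCC1=O | intermediate
14 | trans-fused 4,4,8,10-tetramethyl-9-(triethylsilyloxy)-Δ7-octalin-3-one (5α-H, 10β-methyl; C9 epimers) | CC=1C(O[Si](CC)(CC)CC)[C@@]2(C)CCC(=O)C(C)(C)[C@@H]2CC=1 | intermediate
15 | 4,4,8,10-tetramethyl-9-(triethylsilyloxy)-Δ7-octalin-3β-ol (C9 epimers) | CC=1C(O[Si](CC)(CC)CC)[C@@]2(C)CC[C@H](O)C(C)(C)[C@@H]2CC=1 | intermediate
16 | 3β-[(tert-butyldimethylsilyl)oxy]-4,4,8,10-tetramethyl-9-(triethylsilyloxy)-Δ7-octalin (C9 epimers) | CC=1C(O[Si](CC)(CC)CC)[C@@]2(C)CC[C@H](O[Si](C)(C)C(C)(C)C)C(C)(C)[C@@H]2CC=1 | intermediate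
17 | 3β-[(tert-butyldimethylsilyl)oxy]-4,4,8,10-tetramethyl-Δ7-octalin-9-ol (C9 epimers) | CC=1C(O)[C@@]2(C)CC[C@H](O[Si](C)(C)C(C)(C)C)C(C)(C)[C@@H]2CC=1 | intermediate
18 | 3β-[(tert-butyldimethylsilyl)oxy]-4,4,8,10-tetramethyl-Δ7-octalin-9-one | CC=1C(=O)[C@@]2(C)CC[C@H](O[Si](C)(C)C(C)(C)C)C(C)(C)[C@@H]2CC=1 | intermediate
19 | 3β-[(tert-butyldimethylsilyl)oxy]-4,4,8,10-tetramethyl-octalin-6,8-dien-9-yl trifluoromethanesulfonate | CC1=C(OS(=O)(=O)C(F)(F)F)[C@@]2(C)CC[C@H](O[Si](C)(C)C(C)(C)C)C(C)(C)[C@@H]2C=C1 | intermediate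
20 | (2E,6E)-farnesyl acetate | CC(=O)OC/C=C(\C)CC/C=C(\C)CCC=C(C)C | starting material
21 | (6S,7S,10S)-6,7:10,11-diepoxy-(2E)-farnesyl acetate | CC(=O)OC/C=C(\C)CC[C@@H]1O[C@@]1(C)CC[C@@H]1OC1(C)C | intermediate
22 | [2,2,5a-trimethyl-7-methylidene-3-(trimethylsilyloxy)decahydro-1-benzoxepin-6-yl]methyl acetate | CC(=O)OC[C@@H]1C(=C)CC[C@@H]2OC(C)(C)[C@@H](O[Si](C)(C)C)CC[C@]21C | intermediate
23 | [2,2,5a,7-tetramethyl-3-(trimethylsilyloxy)decahydro-1-benzoxepin-6-yl]methyl acetate | CC(=O)OC[C@@H]1[C@H](C)CC[C@@H]2OC(C)(C)[C@@H](O[Si](C)(C)C)CC[C@]21C | intermediate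
24 | 6-(hydroxymethyl)-2,2,5a,7-tetramethyldecahydro-1-benzoxepin-3-ol | OC[C@@H]1[C@H](C)CC[C@@H]2OC(C)(C)[C@@H](O)CC[C@]21C | intermediate
25 | 3-hydroxy-2,2,5a,7-tetramethyldecahydro-1-benzoxepine-6-carbaldehyde | O=C[C@@H]1[C@H](C)CC[C@@H]2OC(C)(C)[C@@H](O)CC[C@]21C | intermediate
26 | methyltriphenylphosphonium bromide | C[P+](c1ccccc1)(c1ccccc1)c1ccccc1.[Br-] | starting material
27 | 6-ethenyl-2,2,5a,7-tetramethyldecahydro-1-benzoxepin-3-ol | C=C[C@@H]1[C@H](C)CC[C@@H]2OC(C)(C)[C@@H](O)CC[C@]21C | intermediate
28 | B-alkyl-9-borabicyclo[3.3.1]nonane of 27 (hydroxyl as its 9-BBN borinate) | C(C[C@@H]1[C@H](C)CC[C@@H]2OC(C)(C)[C@@H](OB3C4CCCC3CCC4)CC[C@]21C)B1C2CCCC1CCC2 | intermediate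
29 | 3-O-(tert-butyldimethylsilyl)-21-hydroxy coupled product | CC1=C(CC[C@@H]2[C@H](C)CC[C@@H]3OC(C)(C)[C@@H](O)CC[C@]32C)[C@@]2(C)CC[C@H](O[Si](C)(C)C(C)(C)C)C(C)(C)[C@@H]2C=C1 | intermediate
30 | 3-O-(tert-butyldimethylsilyl) ether of the target | CC1=C(CC[C@@H]2[C@H](C)CC[C@@H]3OC(C)(C)C(=O)CC[C@]32C)[C@@]2(C)CC[C@H](O[Si](C)(C)C(C)(C)C)C(C)(C)[C@@H]2C=C1 | intermediate
31 | CNP0106412.1 | CC1=C(CC[C@@H]2[C@H](C)CC[C@@H]3OC(C)(C)C(=O)CC[C@]32C)[C@@]2(C)CC[C@H](O)C(C)(C)[C@@H]2C=C1 | target

**Step count**
Total: 22 steps. Longest linear sequence: 14 steps (1–4, 7–13, 20–22).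

**Steps most likely to fail**

Step 9 (Proposed new method). The rhodium may insert only into the unhindered C2–C3 bond, the acyl rhodium may lose carbon monoxide, the tertiary alkylrhodium may undergo β-hydride elimination before reductive elimination, or the olefin may insert from the wrong face and give the cis ring fusion. The fallback sets the gem-dimethyl carbon and H5 after the ring expansion, with known chemistry. It sets out from aldehyde 7 and comes back at 14. Commercial pent-3-yn-1-ol is oxidised (Dess–Martin periodinane) to pent-3-ynal F1, which under the conditions of step 6 with 10 should give (2Z)-2-iodohept-2-en-5-yne F2. Nozaki–Hiyama–Kishi coupling with 7 would give (2R)-2-[(2Z)-1-hydroxy-2-methylhept-2-en-5-yn-1-yl]-2-methylcyclobutan-1-one F3, and Et3SiOTf/2,6-lutidine its triethylsilyl ether F4. The rhodium-catalysed cut-and-sew of cyclobutanones with an alkyne on the α-carbon ([Rh(C2H4)2Cl]2, PMe2Ph, dioxane) is a known fused-ring synthesis and should give 4,8,10-trimethyl-9-(triethylsilyloxy)-octalin-4,7-dien-3-one F5. Reductive methylation (Li, NH3, t-BuOH, THF, −78 °C; then MeI) should protonate C5 axially (trans ring fusion) and methylate the C4 enolate, which is compound 14.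

Step 20. Oxidative addition or transmetalation at the hindered tetrasubstituted dienyl triflate may be slow, so that protodeboronation of 28 or hydrolysis of 19 takes over. The fallback makes C9–C11 by carbonyl addition; it sets out from olefin 27 and enone 18 and comes back at 29. Hydroboration of 27 (9-BBN) and iodination (I2, NaOMe) would give the primary iodide 6-(2-iodoethyl)-2,2,5a,7-tetramethyldecahydro-1-benzoxepin-3-ol F6. Its dilithio derivative (t-BuLi, 3 equiv, Et2O, −78 °C; then CeCl3) should add to the C9 carbonyl of 18 to give the tertiary allylic alcohol F7. Mild acid (camphorsulfonic acid cat., benzene, rt) should ionise only this tertiary allylic alcohol, and loss of H6 gives the conjugated C6=C7–C8=C9 diene, which is compound 29.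

Step 7. The β-keto aldehyde 7 may be lost by retro-Claisen ring opening or deformylation, or the organochromium reagent may add to the strained ketone. The fallback attaches the side arm before the four-membered ring is made; it sets out from allylic alcohol 4 (and uses 11) and comes back at 12. MnO2 oxidation of 4 would give 2-cyclopropylidenepropanal F8. The alkenyllithium from 11 (t-BuLi, Et2O, −78 °C) should add to it to give racemic (4Z)-2-cyclopropylidene-4,8-dimethylnona-4,7-dien-3-ol F9. Sharpless kinetic resolution (Ti(OiPr)4, L-(+)-diisopropyl tartrate, t-BuOOH 0.6 equiv, CH2Cl2, −20 °C) should epoxidise the cyclopropylidene olefin of the fast-reacting enantiomer; the epoxide rearranges as in step 3 and gives 12 as a single C9 epimer.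

**Further compounds**
F1 | step 9 | pent-3-ynal | CC#CCC=O
F2 | step 9 | (2Z)-2-iodohept-2-en-5-yne | C/C(I)=C/CC#CC
F3 | step 9 | (2R)-2-[(2Z)-1-hydroxy-2-methylhept-2-en-5-yn-1-yl]-2-methylcyclobutan-1-one (C9 epimers) | CC#CC/C=C(/C)C(O)[C@@]1(C)CCC1=O
F4 | step 9 | (2R)-2-methyl-2-[(2Z)-2-methyl-1-(triethylsilyloxy)hept-2-en-5-yn-1-yl]cyclobutan-1-one (C9 epimers) | CC#CC/C=C(/C)C(O[Si](CC)(CC)CC)[C@@]1(C)CCC1=O
F5 | step 9 | 4,8,10-trimethyl-9-(triethylsilyloxy)-octalin-4,7-dien-3-one (10β-methyl; C9 epimers) | CC=1C(O[Si](CC)(CC)CC)[C@@]2(C)CCC(=O)C(C)=C2CC=1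
F6 | step 20 | 6-(2-iodoethyl)-2,2,5a,7-tetramethyldecahydro-1-benzoxepin-3-ol | ICC[C@@H]1[C@H](C)CC[C@@H]2OC(C)(C)[C@@H](O)CC[C@]21C
F7 | step 20 | tertiary allylic alcohol from 1,2-addition of the right-half alkyl group to C9 of 18 (C9 epimers) | CC=1C(O)(CC[C@@H]3[C@H](C)CC[C@@H]4OC(C)(C)[C@@H](O)CC[C@]43C)[C@@]2(C)CC[C@H](O[Si](C)(C)C(C)(C)C)C(C)(C)[C@@H]2CC=1
F8 | step 7 | 2-cyclopropylidenepropanal | CC(C=O)=C1CC1
F9 | step 7 | (4Z)-2-cyclopropylidene-4,8-dimethylnona-4,7-dien-3-ol (racemic) | CC(C)=CC/C=C(/C)C(O)C(C)=C1CC1
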